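Ring numbering used throughout: O1, C2 (stereocenter), C3 (C=O), C4 (C–OH), C5 (ring C=, bears the hexenyl chain), C6 (CH2).
Cuts, in retrosynthetic order: the C3 oxygen (ketone α-oxidation, last); O1–C6 and C5–C6 together (C6 as a formaldehyde unit); then C2–C3 and C4–C5 in one event.
Enabling feature: C5 is trigonal in the target (enol C4=C5) and C3–C4 maps onto a 1-alkoxyvinyl unit, so C5 can carry a temporary boron-bearing stereocenter that passes its chirality to C2 in a chair allylboration and is then erased.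
Forward: an enoate aldehyde (with the hexanoate arm), 1-ethoxyvinyl pinacol boronate (C3–C4) and a carbamate carrying the hexenyl chain (C5) are joined as an open chain in one flask; the pyranone ring then closes by insertion of C6 (methoxymethyl oxocarbenium ion onto the enol ether); C3 hydroxylation, deprotection and oxidation give the 3,4-dione, which enolises to the C4 enol, the C5 and C3 epimer mixtures converging there.
Stereochemistry: C2 from (−)-sparteine by way of the transient C5 centre; the two side-chain centres from ethyl (S)-3-hydroxybutanoate by Fráter–Seebach anti-methylation; the enoate (E) geometry by syn-carbocupration, the side-chain (E)-alkene by Julia–Kocienski olefination.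

Key step: step 11

Remark: the target is taken as the 4-hydroxy-3-one (diosphenol) tautomer drawn, assumed to be the preferred enol of the 3,4-dione; tert-butyl 6-hydroxyhexanoate, the dioxolanylmethyl Grignard reagent and the 1-ethoxyvinyl pinacol boronate are taken as commercial.

Step 1
Reactants: 1 but-2-ynoic acid; 2 tert-butyl 6-hydroxyhexanoate
Product: 3 6-(tert-butoxy)-6-oxohexyl but-2-ynoate
Conditions: DCC, DMAP (cat.), CH2Cl2, 0 °C → rt
Reagents that add atoms: none
Why: Steglich esterification joins the acid and the primary alcohol under neutral conditions that leave the alkyne and the tert-butyl ester untouched.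

Step 2
Reactants: 3 6-(tert-butoxy)-6-oxohexyl but-2-ynoate; 4 (1,3-dioxolan-2-ylmethyl)magnesium bromide
Product: 6 6-(tert-butoxy)-6-oxohexyl (E)-4-(1,3-dioxolan-2-yl)-3-methylbut-2-enoate, via alkenylcopper adduct 5 (not isolated)
Conditions: 4, CuI, THF, −40 °C; then 3, −78 °C; aq. NH4Cl at −78 °C
Reagents that add atoms: none
Why: Conjugate addition of the organocopper reagent to the ynoate is a syn carbocupration, so protonation of alkenylcopper 5 with retention should place the new CH2 group cis to H and trans to the ester, which sets the (E)-trisubstituted enoate.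

Step 3
Reactants: 6 6-(tert-butoxy)-6-oxohexyl (E)-4-(1,3-dioxolan-2-yl)-3-methylbut-2-enoate
Product: 7 6-(tert-butoxy)-6-oxohexyl (E)-3-methyl-5-oxopent-2-enoate
Conditions: 1 M aq. HCl, THF, 0 °C → rt; used crude at once
Reagents that add atoms: water O
Why: Dilute aqueous acid hydrolysis of the dioxolane should free the aldehyde while the tert-butyl ester survives, and the β,γ-unsaturated aldehyde is not stored.

Step 4
Reactants: 8 3-bromopropan-1-ol; 9 1-phenyl-1H-tetrazole-5-thiol
Product: 10 3-((1-phenyl-1H-tetrazol-5-yl)thio)propan-1-ol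
Conditions: K2CO3, acetone, rt
Reagents that add atoms: none
Why: SN2 S-alkylation of the acidic tetrazole thiol by the primary bromide.

Step 5
Reactants: 10 3-((1-phenyl-1H-tetrazol-5-yl)thio)propan-1-ol
Product: 11 3-((1-phenyl-1H-tetrazol-5-yl)thio)propyl N,N-diisopropylcarbamate
Conditions: i-Pr2NC(O)Cl, Et3N, DMAP (cat.), CH2Cl2, reflux
Reagents that add atoms: N,N-diisopropylcarbamoyl chloride CC(C)N(C(C)C)C(Cl)=O
Why: O-carbamoylation of the primary alcohol installs the group that later directs α-lithiation and serves as the leaving group in the 1,2-metallate shift.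

Step 6
Reactants: 11 3-((1-phenyl-1H-tetrazol-5-yl)thio)propyl N,N-diisopropylcarbamate
Product: 12 3-((1-phenyl-1H-tetrazol-5-yl)sulfonyl)propyl N,N-diisopropylcarbamate
Conditions: 30% aq. H2O2, (NH4)6Mo7O24·4H2O (cat.), EtOH, 0 °C → rt
Reagents that add atoms: hydrogen peroxide OO
Why: Molybdate-catalysed peroxide oxidation converts the sulfide into the sulfone needed for the Julia–Kocienski olefination without touching the carbamate.

Step 7
Reactants: 13 ethyl (S)-3-hydroxybutanoate
Product: 15 ethyl (2S,3S)-3-hydroxy-2-methylbutanoate, via dilithium alkoxide enolate 14 (not isolated)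
Conditions: LiN(i-Pr)2 (2.2 equiv), THF, −78 → −20 °C; MeI, DMPU, −78 → 0 °C; H2O
Reagents that add atoms: iodomethane CI
Why: Fráter–Seebach alkylation, in which the chelated dianion 14 is methylated on the face opposite the C3 methyl group, so the chiral-pool (3S) carbinol sets the new (2S) centre anti to it.

Step 8
Reactants: 15 ethyl (2S,3S)-3-hydroxy-2-methylbutanoate
Product: 16 ethyl (2S,3S)-3-(tert-butyldimethylsilyloxy)-2-methylbutanoate
Conditions: t-BuMe2SiCl, imidazole, DMF, rt
Reagents that add atoms: tert-butyldimethylsilyl chloride CC(C)(C)[Si](C)(C)Cl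
Why: Standard silylation protects the secondary alcohol for the reduction and the organolithium chemistry ahead.

Step 9
Reactants: 16 ethyl (2S,3S)-3-(tert-butyldimethylsilyloxy)-2-methylbutanoate
Product: 17 (2S,3S)-3-(tert-butyldimethylsilyloxy)-2-methylbutanal
Conditions: i-Bu2AlH (1.05 equiv), CH2Cl2, −78 °C; MeOH, then aq. potassium sodium tartrate
Reagents that add atoms: none
Why: Partial reduction at −78 °C stops at the tetrahedral aluminium hemiacetal, which should release the aldehyde on work-up without epimerising the α-centre.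

Step 10
Reactants: 12 3-((1-phenyl-1H-tetrazol-5-yl)sulfonyl)propyl N,N-diisopropylcarbamate; 17 (2S,3S)-3-(tert-butyldimethylsilyloxy)-2-methylbutanal
Product: 19 (3E,5R,6S)-6-(tert-butyldimethylsilyloxy)-5-methylhept-3-en-1-yl N,N-diisopropylcarbamate, via potassium sulfonyl carbanion 18 (not isolated)
Conditions: KN(SiMe3)2, DME, −60 °C; then 17, −60 °C → rt
Reagents that add atoms: none
Why: Julia–Kocienski olefination, in which addition of carbanion 18 to the α-branched aldehyde, Smiles rearrangement and loss of SO2 and tetrazololate should give the (E)-alkene selectively.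

Step 11
Reactants: 19 (3E,5R,6S)-6-(tert-butyldimethylsilyloxy)-5-methylhept-3-en-1-yl N,N-diisopropylcarbamate; 20 2-(1-ethoxyvinyl)-4,4,5,5-tetramethyl-1,3,2-dioxaborolane; 7 6-(tert-butoxy)-6-oxohexyl (E)-3-methyl-5-oxopent-2-enoate
Product: 24 6-(tert-butoxy)-6-oxohexyl (2E,5S,7E,10E,12R,13S)-13-(tert-butyldimethylsilyloxy)-7-ethoxy-5-hydroxy-3,12-dimethyltetradeca-2,7,10-trienoate, via α-lithio carbamate 21 (not isolated), via boronate complex 22 (not isolated), via allylboronate 23 (not isolated)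
Conditions: s-BuLi, (−)-sparteine, Et2O, −78 °C, 5 h; 20, −78 °C → 35 °C; 7, 0 °C → rt; aq. NaHCO3
Reagents that add atoms: none
Why: s-BuLi/(−)-sparteine removes the pro-S hydrogen next to the carbamate oxygen to give the configurationally stable α-lithio carbamate 21, which is borylated by 20 with retention; the ate complex 22 then undergoes a 1,2-metallate rearrangement in which the 1-ethoxyvinyl group migrates from boron to carbon with inversion and expels the carbamate (C4–C5 bond), and the resulting (R)-2-ethoxyallyl boronate 23 adds to aldehyde 7 through a closed six-membered chair transition state (allylboration, C2–C3 bond) with allylic transposition that makes C5 trigonal. The closest known reaction type is the one-pot lithiation–borylation–allylboration of sparteine-lithiated primary alkyl carbamates with alkenyl pinacol boronates and aldehydes. No ring is closed here: the carbons that will lie in or on the pyranone are joined as an open chain, and the ring follows in step 13. The only new stereocenter, C2, is controlled by the boron-bearing stereocenter at C5, which is consumed in the same event: in the chair the chain on C5 should sit pseudo-axial (clear of the pinacol methyls and of A(1,2) strain with the 2-ethoxy group) and the aldehyde residue equatorial, so that the (R)-boronate delivers the (S)-carbinol and the enol ether with that chain cis to C3. The step needs one chair over the other, because the two chairs give opposite configurations at C2, and bond formation at the CH2 terminus of the allyl unit; the 2-ethoxy substituent together with the pinacol ester should secure the first, and the reluctance of pinacol allylboronates to undergo 1,3-boron shift the second. Chemoselectivity rests on the order of addition, since the organolithium is consumed by the boronate before the aldehyde, with its two esters, enters the flask.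

Step 12
Reactants: 24 6-(tert-butoxy)-6-oxohexyl (2E,5S,7E,10E,12R,13S)-13-(tert-butyldimethylsilyloxy)-7-ethoxy-5-hydroxy-3,12-dimethyltetradeca-2,7,10-trienoate
Product: 25 6-(tert-butoxy)-6-oxohexyl (2E,5S,7E,10E,12R,13S)-13-(tert-butyldimethylsilyloxy)-7-ethoxy-5-(methoxymethoxy)-3,12-dimethyltetradeca-2,7,10-trienoate
Conditions: MeOCH2Cl, i-Pr2NEt, CH2Cl2, 0 °C → rt
Reagents that add atoms: chloromethyl methyl ether COCCl
Why: Alkylation of the secondary alcohol under amine base installs the future C6 as a latent formaldehyde oxocarbenium ion and leaves the acid-labile enol ether intact.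

Step 13
Reactants: 25 6-(tert-butoxy)-6-oxohexyl (2E,5S,7E,10E,12R,13S)-13-(tert-butyldimethylsilyloxy)-7-ethoxy-5-(methoxymethoxy)-3,12-dimethyltetradeca-2,7,10-trienoate
Product: 27 6-(tert-butoxy)-6-oxohexyl (E)-4-((2S,5RS)-5-((2E,4R,5S)-5-(tert-butyldimethylsilyloxy)-4-methylhex-2-en-1-yl)-4-oxooxan-2-yl)-3-methylbut-2-enoate, via mixed ketal 26 (not isolated)
Conditions: Me3SiOTf (0.2 equiv), 2,6-di-tert-butyl-4-methylpyridine, CH2Cl2, −78 °C; then 1 M aq. HCl, THF, 0 °C
Reagents that add atoms: water O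
Why: Me3SiOTf ionises the methoxymethyl ether to an oxocarbenium ion that is captured by the β-carbon of the enol ether in a 6-endo Mukaiyama-type (Prins-type) cyclisation to ketal 26, hydrolysed on work-up to the ketone, while C2 is untouched and the new C5 centre needs no control because it becomes trigonal at the end.

Step 14
Reactants: 27 6-(tert-butoxy)-6-oxohexyl (E)-4-((2S,5RS)-5-((2E,4R,5S)-5-(tert-butyldimethylsilyloxy)-4-methylhex-2-en-1-yl)-4-oxooxan-2-yl)-3-methylbut-2-enoate
Product: 29 6-(tert-butoxy)-6-oxohexyl (E)-4-((2S,3RS,5RS)-5-((2E,4R,5S)-5-(tert-butyldimethylsilyloxy)-4-methylhex-2-en-1-yl)-3-hydroxy-4-oxooxan-2-yl)-3-methylbut-2-enoate, via lithium enolate 28 (not isolated)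
Conditions: LiN(SiMe3)2 (1.1 equiv), THF, −78 °C; 2-(phenylsulfonyl)-3-phenyloxaziridine, −78 °C; pH 7 buffer
Reagents that add atoms: 2-(phenylsulfonyl)-3-phenyloxaziridine O=S(=O)(c1ccccc1)N1OC1c1ccccc1
Why: Kinetic deprotonation should give the less substituted enolate 28 (C3 methylene in preference to the C5 methine), and electrophilic hydroxylation by the N-sulfonyloxaziridine then gives the α-hydroxy ketone, whose C3 configuration is irrelevant.

Step 15
Reactants: 29 6-(tert-butoxy)-6-oxohexyl (E)-4-((2S,3RS,5RS)-5-((2E,4R,5S)-5-(tert-butyldimethylsilyloxy)-4-methylhex-2-en-1-yl)-3-hydroxy-4-oxooxan-2-yl)-3-methylbut-2-enoate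
Product: 30 6-(((E)-4-((2S,3RS,5RS)-3-hydroxy-5-((2E,4R,5S)-5-hydroxy-4-methylhex-2-en-1-yl)-4-oxooxan-2-yl)-3-methylbut-2-enoyl)oxy)hexanoic acid
Conditions: CF3CO2H/CH2Cl2/H2O (9:9:1), 0 °C → rt; toluene co-evaporation
Reagents that add atoms: none
Why: Aqueous trifluoroacetic acid cleaves the tert-butyl ester (loss of isobutene) and the secondary silyl ether in one operation, at a stage where C2 is not yet alpha to a ketone.

Step 16
Reactants: 30 6-(((E)-4-((2S,3RS,5RS)-3-hydroxy-5-((2E,4R,5S)-5-hydroxy-4-methylhex-2-en-1-yl)-4-oxooxan-2-yl)-3-methylbut-2-enoyl)oxy)hexanoic acid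
Product: 31 6,7-diketothiomarinolic acid C6, 6-(((E)-4-((2S)-4-hydroxy-5-((2E,4R,5S)-5-hydroxy-4-methylhex-2-en-1-yl)-3-oxo-3,6-dihydro-2H-pyran-2-yl)-3-methylbut-2-enoyl)oxy)hexanoic acid
Conditions: Cu(OAc)2·H2O (2.2 equiv), MeOH/H2O/AcOH, rt, Ar; aq. citric acid work-up
Reagents that add atoms: none
Why: Cu(OAc)2 oxidises α-hydroxy ketones to 1,2-diones chemoselectively beside the isolated secondary alcohol and the alkenes, and the dione should enolise toward the fully substituted C5 (both C5 epimers converge) under weakly acidic conditions that should spare the C2 centre.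

Compound list
1 | but-2-ynoic acid | CC#CC(=O)O | starting material
2 | tert-butyl 6-hydroxyhexanoate | CC(C)(C)OC(=O)CCCCCO | starting material
3 | 6-(tert-butoxy)-6-oxohexyl but-2-ynoate | CC#CC(=O)OCCCCCC(=O)OC(C)(C)C | intermediate
4 | (1,3-dioxolan-2-ylmethyl)magnesium bromide | Br[Mg]CC1OCCO1 | starting material
5 | alkenylcopper adduct of 3 (copper on C2 of the butenoate, cis to the new CH2 group) | CC(C)(C)OC(=O)CCCCCOC(=O)/C([Cu])=C(\C)CC1OCCO1 | intermediate
6 | 6-(tert-butoxy)-6-oxohexyl (E)-4-(1,3-dioxolan-2-yl)-3-methylbut-2-enoate | CC(C)(C)OC(=O)CCCCCOC(=O)/C=C(\C)CC1OCCO1 | intermediate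
7 | 6-(tert-butoxy)-6-oxohexyl (E)-3-methyl-5-oxopent-2-enoate | CC(C)(C)OC(=O)CCCCCOC(=O)/C=C(\C)CC=O | intermediate
8 | 3-bromopropan-1-ol | OCCCBr | starting material
9 | 1-phenyl-1H-tetrazole-5-thiol | Sc1nnnn1-c1ccccc1 | starting material
10 | 3-((1-phenyl-1H-tetrazol-5-yl)thio)propan-1-ol | OCCCSc1nnnn1-c1ccccc1 | intermediate
11 | 3-((1-phenyl-1H-tetrazol-5-yl)thio)propyl N,N-diisopropylcarbamate | CC(C)N(C(C)C)C(=O)OCCCSc1nnnn1-c1ccccc1 | intermediate
12 | 3-((1-phenyl-1H-tetrazol-5-yl)sulfonyl)propyl N,N-diisopropylcarbamate | CC(C)N(C(C)C)C(=O)OCCCS(=O)(=O)c1nnnn1-c1ccccc1 | intermediate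
13 | ethyl (S)-3-hydroxybutanoate | CCOC(=O)C[C@H](C)O | starting material
14 | dilithium alkoxide enolate of 13 | [Li+].[Li+].CCOC([O-])=C[C@H](C)[O-] | intermediate
15 | ethyl (2S,3S)-3-hydroxy-2-methylbutanoate | CCOC(=O)[C@@H](C)[C@H](C)O | intermediate
16 | ethyl (2S,3S)-3-(tert-butyldimethylsilyloxy)-2-methylbutanoate | CCOC(=O)[C@@H](C)[C@H](C)O[Si](C)(C)C(C)(C)C | intermediate
17 | (2S,3S)-3-(tert-butyldimethylsilyloxy)-2-methylbutanal | O=C[C@@H](C)[C@H](C)O[Si](C)(C)C(C)(C)C | intermediate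
18 | potassium α-sulfonyl carbanion of 12 | [K+].CC(C)N(C(C)C)C(=O)OCC[CH-]S(=O)(=O)c1nnnn1-c1ccccc1 | intermediate
19 | (3E,5R,6S)-6-(tert-butyldimethylsilyloxy)-5-methylhept-3-en-1-yl N,N-diisopropylcarbamate | CC(C)N(C(C)C)C(=O)OCC/C=C/[C@@H](C)[C@H](C)O[Si](C)(C)C(C)(C)C | intermediate
20 | 2-(1-ethoxyvinyl)-4,4,5,5-tetramethyl-1,3,2-dioxaborolane | CCOC(=C)B1OC(C)(C)C(C)(C)O1 | starting material
21 | (S)-α-lithio carbamate from 19 (lithium on C1 of the heptenyl chain, sparteine ligand not drawn) | [Li][C@H](OC(=O)N(C(C)C)C(C)C)C/C=C/[C@@H](C)[C@H](C)O[Si](C)(C)C(C)(C)C | intermediate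
22 | lithium boronate (ate) complex of 21 and 20 | [Li+].CCOC(=C)[B-]1(OC(C)(C)C(C)(C)O1)[C@H](OC(=O)N(C(C)C)C(C)C)C/C=C/[C@@H](C)[C@H](C)O[Si](C)(C)C(C)(C)C | intermediate
23 | 2-((3R,5E,7R,8S)-8-(tert-butyldimethylsilyloxy)-2-ethoxy-7-methylnona-1,5-dien-3-yl)-4,4,5,5-tetramethyl-1,3,2-dioxaborolane | CCOC(=C)[C@@H](C/C=C/[C@@H](C)[C@H](C)O[Si](C)(C)C(C)(C)C)B1OC(C)(C)C(C)(C)O1 | intermediate
24 | 6-(tert-butoxy)-6-oxohexyl (2E,5S,7E,10E,12R,13S)-13-(tert-butyldimethylsilyloxy)-7-ethoxy-5-hydroxy-3,12-dimethyltetradeca-2,7,10-trienoate | CC(C)(C)OC(=O)CCCCCOC(=O)/C=C(\C)C[C@H](O)C/C(OCC)=C\C/C=C/[C@@H](C)[C@H](C)O[Si](C)(C)C(C)(C)C | intermediate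
25 | 6-(tert-butoxy)-6-oxohexyl (2E,5S,7E,10E,12R,13S)-13-(tert-butyldimethylsilyloxy)-7-ethoxy-5-(methoxymethoxy)-3,12-dimethyltetradeca-2,7,10-trienoate | CC(C)(C)OC(=O)CCCCCOC(=O)/C=C(\C)C[C@H](OCOC)C/C(OCC)=C\C/C=C/[C@@H](C)[C@H](C)O[Si](C)(C)C(C)(C)C | intermediate
26 | mixed ethyl methyl ketal of 27 at C4 of the oxane ring | CC(C)(C)OC(=O)CCCCCOC(=O)/C=C(\C)C[C@H]1CC(OC)(OCC)C(C/C=C/[C@@H](C)[C@H](C)O[Si](C)(C)C(C)(C)C)CO1 | intermediate
27 | 6-(tert-butoxy)-6-oxohexyl (E)-4-((2S,5RS)-5-((2E,4R,5S)-5-(tert-butyldimethylsilyloxy)-4-methylhex-2-en-1-yl)-4-oxooxan-2-yl)-3-methylbut-2-enoate | CC(C)(C)OC(=O)CCCCCOC(=O)/C=C(\C)C[C@H]1CC(=O)C(C/C=C/[C@@H](C)[C@H](C)O[Si](C)(C)C(C)(C)C)CO1 | intermediate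
28 | lithium enolate of 27 (C3=C4) | CC(C)(C)OC(=O)CCCCCOC(=O)/C=C(\C)C[C@H]1C=C([O-])C(C/C=C/[C@@H](C)[C@H](C)O[Si](C)(C)C(C)(C)C)CO1.[Li+] | intermediate
29 | 6-(tert-butoxy)-6-oxohexyl (E)-4-((2S,3RS,5RS)-5-((2E,4R,5S)-5-(tert-butyldimethylsilyloxy)-4-methylhex-2-en-1-yl)-3-hydroxy-4-oxooxan-2-yl)-3-methylbut-2-enoate | CC(C)(C)OC(=O)CCCCCOC(=O)/C=C(\C)C[C@H]1C(O)C(=O)C(C/C=C/[C@@H](C)[C@H](C)O[Si](C)(C)C(C)(C)C)CO1 | intermediate
30 | 6-(((E)-4-((2S,3RS,5RS)-3-hydroxy-5-((2E,4R,5S)-5-hydroxy-4-methylhex-2-en-1-yl)-4-oxooxan-2-yl)-3-methylbut-2-enoyl)oxy)hexanoic acid | OC(=O)CCCCCOC(=O)/C=C(\C)C[C@H]1C(O)C(=O)C(C/C=C/[C@@H](C)[C@H](C)O)CO1 | intermediate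
31 | 6,7-diketothiomarinolic acid C6 | C/C(=C\C(=O)OCCCCCC(=O)O)C[C@@H]1OCC(C/C=C/[C@@H](C)[C@H](C)O)=C(O)C1=O | target

Total step count: 16. Longest linear sequence: 10 steps (steps 7 to 16, from ethyl (S)-3-hydroxybutanoate).

Steps most likely to fail

Step 11. The electron-rich ethoxyvinyl group may migrate sluggishly in the 1,2-metallate shift. The amine and lithium carbamate in the flask may move the double bond of aldehyde 7 into conjugation with the formyl group. Leakage through the second chair would erode the configuration at C2. The fallback builds the ring by cycloaddition; it sets out from 7 and 17 and comes back at 27. Aldehyde 7 and (E)-1-methoxy-3-(trimethylsilyloxy)buta-1,3-diene would undergo an enantioselective hetero-Diels–Alder reaction under Ti(OiPr)4/BINOL catalysis (the BINOL antipode chosen for the (S) adduct) to the primary cycloadduct 6-(tert-butoxy)-6-oxohexyl (E)-4-((2S)-6-methoxy-4-(trimethylsilyloxy)-3,6-dihydro-2H-pyran-2-yl)-3-methylbut-2-enoate F1. Brief treatment with CF3CO2H would convert this, with loss of methanol and the silyl group, into 6-(tert-butoxy)-6-oxohexyl (E)-3-methyl-4-((S)-4-oxo-3,4-dihydro-2H-pyran-2-yl)but-2-enoate F2. In parallel, aldehyde 17 would be homologated by Horner–Wadsworth–Emmons reaction (triethyl phosphonoacetate, NaH) to ethyl (2E,4R,5S)-5-(tert-butyldimethylsilyloxy)-4-methylhex-2-enoate F3, reduced with i-Bu2AlH to (2E,4R,5S)-5-(tert-butyldimethylsilyloxy)-4-methylhex-2-en-1-ol F4, and converted under Appel conditions (CBr4, PPh3) into ((2S,3R,4E)-6-bromo-3-methylhex-4-en-2-yl)oxy(tert-butyl)dimethylsilane F5. Conjugate reduction of F2 with LiB(s-Bu)3H at −78 °C should give the C4–C5 lithium enolate of the oxan-4-one F6 regiospecifically, and its alkylation with F5 would give 27.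

Step 13. The cation chemistry may reopen the C2–C3 bond (retro-addition of the 2-oxonia-Cope type), which would scramble C2, or the enol ether may hydrolyse before the ring closes. The fallback avoids cations at C2; it sets out from 24 and comes back at 27. Enol ether 24 would be treated with dimethyl(methylene)ammonium iodide (Mannich reaction at the enol ether β-carbon, aqueous work-up) to give 6-(tert-butoxy)-6-oxohexyl (2E,5S,10E,12R,13S)-13-(tert-butyldimethylsilyloxy)-8-((dimethylamino)methyl)-5-hydroxy-3,12-dimethyl-7-oxotetradeca-2,10-dienoate F7. N-Methylation with MeI would give the trimethylammonium iodide of F7, F8, and NaHCO3 would eliminate trimethylamine to the α-methylene ketone 6-(tert-butoxy)-6-oxohexyl (2E,5S,10E,12R,13S)-13-(tert-butyldimethylsilyloxy)-5-hydroxy-3,12-dimethyl-8-methylene-7-oxotetradeca-2,10-dienoate F9. Its C5 hydroxyl should then close the ring by 6-endo oxa-Michael addition (cat. DBU) to give 27.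

Step 14. Enolisation may not discriminate cleanly between C3 and C5, and the enolate may open the ring by β-elimination of O1. The fallback uses a condensation that only a methylene can undergo; it sets out from 27 and comes back at 31. Ketone 27 would be condensed with tert-butoxybis(dimethylamino)methane at C3 to give the enaminone 6-(tert-butoxy)-6-oxohexyl (E)-4-((2S,5RS)-5-((2E,4R,5S)-5-(tert-butyldimethylsilyloxy)-4-methylhex-2-en-1-yl)-3-((dimethylamino)methylene)-4-oxooxan-2-yl)-3-methylbut-2-enoate F10. Photo-oxygenation (O2, rose bengal, visible light) should cleave the enamine double bond with loss of dimethylformamide to the 3,4-dione, which enolises to the protected diosphenol 6-(tert-butoxy)-6-oxohexyl (E)-4-((S)-5-((2E,4R,5S)-5-(tert-butyldimethylsilyloxy)-4-methylhex-2-en-1-yl)-4-hydroxy-3-oxo-3,6-dihydro-2H-pyran-2-yl)-3-methylbut-2-enoate F11. CF3CO2H/CH2Cl2/H2O would then remove the tert-butyl ester and the silyl ether to give 31.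

Further compounds
F1 | step 11 | 6-(tert-butoxy)-6-oxohexyl (E)-4-((2S)-6-methoxy-4-(trimethylsilyloxy)-3,6-dihydro-2H-pyran-2-yl)-3-methylbut-2-enoate | CC(C)(C)OC(=O)CCCCCOC(=O)/C=C(\C)C[C@H]1CC(O[Si](C)(C)C)=CC(OC)O1
F2 | step 11 | 6-(tert-butoxy)-6-oxohexyl (E)-3-methyl-4-((S)-4-oxo-3,4-dihydro-2H-pyran-2-yl)but-2-enoate | CC(C)(C)OC(=O)CCCCCOC(=O)/C=C(\C)C[C@H]1CC(=O)C=CO1
F3 | step 11 | ethyl (2E,4R,5S)-5-(tert-butyldimethylsilyloxy)-4-methylhex-2-enoate | CCOC(=O)/C=C/[C@@H](C)[C@H](C)O[Si](C)(C)C(C)(C)C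
F4 | step 11 | (2E,4R,5S)-5-(tert-butyldimethylsilyloxy)-4-methylhex-2-en-1-ol | OC/C=C/[C@@H](C)[C@H](C)O[Si](C)(C)C(C)(C)C
F5 | step 11 | ((2S,3R,4E)-6-bromo-3-methylhex-4-en-2-yl)oxy(tert-butyl)dimethylsilane | BrC/C=C/[C@@H](C)[C@H](C)O[Si](C)(C)C(C)(C)C
F6 | step 11 | lithium enolate from conjugate reduction of F2 | CC(C)(C)OC(=O)CCCCCOC(=O)/C=C(\C)C[C@H]1CC([O-])=CCO1.[Li+]
F7 | step 13 | 6-(tert-butoxy)-6-oxohexyl (2E,5S,10E,12R,13S)-13-(tert-butyldimethylsilyloxy)-8-((dimethylamino)methyl)-5-hydroxy-3,12-dimethyl-7-oxotetradeca-2,10-dienoate | CC(C)(C)OC(=O)CCCCCOC(=O)/C=C(\C)C[C@H](O)CC(=O)C(CN(C)C)C/C=C/[C@@H](C)[C@H](C)O[Si](C)(C)C(C)(C)C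
F8 | step 13 | trimethylammonium iodide of F7 | CC(C)(C)OC(=O)CCCCCOC(=O)/C=C(\C)C[C@H](O)CC(=O)C(C[N+](C)(C)C)C/C=C/[C@@H](C)[C@H](C)O[Si](C)(C)C(C)(C)C.[I-]
F9 | step 13 | 6-(tert-butoxy)-6-oxohexyl (2E,5S,10E,12R,13S)-13-(tert-butyldimethylsilyloxy)-5-hydroxy-3,12-dimethyl-8-methylene-7-oxotetradeca-2,10-dienoate | CC(C)(C)OC(=O)CCCCCOC(=O)/C=C(\C)C[C@H](O)CC(=O)C(=C)C/C=C/[C@@H](C)[C@H](C)O[Si](C)(C)C(C)(C)C
F10 | step 14 | 6-(tert-butoxy)-6-oxohexyl (E)-4-((2S,5RS)-5-((2E,4R,5S)-5-(tert-butyldimethylsilyloxy)-4-methylhex-2-en-1-yl)-3-((dimethylamino)methylene)-4-oxooxan-2-yl)-3-methylbut-2-enoate | CC(C)(C)OC(=O)CCCCCOC(=O)/C=C(\C)C[C@@H]1OCC(C/C=C/[C@@H](C)[C@H](C)O[Si](C)(C)C(C)(C)C)C(=O)C1=CN(C)C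
F11 | step 14 | 6-(tert-butoxy)-6-oxohexyl (E)-4-((S)-5-((2E,4R,5S)-5-(tert-butyldimethylsilyloxy)-4-methylhex-2-en-1-yl)-4-hydroxy-3-oxo-3,6-dihydro-2H-pyran-2-yl)-3-methylbut-2-enoate | CC(C)(C)OC(=O)CCCCCOC(=O)/C=C(\C)C[C@@H]1OCC(C/C=C/[C@@H](C)[C@H](C)O[Si](C)(C)C(C)(C)C)=C(O)C1=O
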